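Readings and results stem from a simulated flask for substances that don't exist; noise was put on by code.

Lay the earlier runs side by side and read them stage by stage.

| setting | dawn | dusk | noon | flask |
|---|---|---|---|---|
| D | 0.070 M | 0.28 M | 0.14 M | 0.14 M |
| E | 1.5 equiv | 1.5 equiv | 3 equiv | 1.50 equiv |
| remark | run made earlier | run made earlier | run made earlier |  |
| time |  |  |  | 5.0 min |
| volume of the second phase over the first |  |  |  | 0.25 |

- dawn (time / min: DG / %): 1.00: 2; 2.00: 4; 3.00: 7; 4.00: 9; 5.00: 15
- dusk (time / min: DG / %): 0.417: 1; 0.833: 3; 1.33: 9; 2.50: 15; 5.00: 26
- noon (time / min: DG / %): 0.417: 1; 0.833: 4; 1.33: 12; 2.50: 21; 5.00: 27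

(scatter of a reading: 1.5 percentage points)

- in the second phase: E; everything else is in the first
- charges count per volume of the first phase; a concentration in a rate is the amount of a species over the volume of its own phase; every rate counts per litre of the first phase
- the earlier runs were read with a standard deviation of 1.5 percentage points
- the earlier runs hold the two phases in the same ratio of volumes as the flask asked about

- amount of DG at 5.0 min, in percent of the D charged
- the change that raises the amount of DG at 5.0 min, in percent of the D charged most ("none" if none brings more than 2 percentage points) (maple / birch / none)
- amount of DG at 5.0 min, in percent of the D charged, after birch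

- maple: doubling the transfer coefficient of E, all else as stated
- birch: doubling the amount of E, all else as stated

In the first instants I read a lag: the dusk run held 1% DG at 0.417 min and the noon run 1%, against a scatter of 1.5 percentage points. I took this as E still crossing into the first phase.

In the middle, from 0.833 min to 1.33 min, the dusk run gained 6 points and the noon run 8 points.

Towards the end the two runs, which hold the same E per litre, stayed in the same order: the noon run read 6 points above the dusk run at 2.50 min and 1 point above it at 5.00 min. Each of these readings carries a scatter of 1.5 points, so I read no change of pace from them. For the flask I looked to c(D) at fixed equivalents.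

From the dawn run to the dusk run, c(D) rose 4.00-fold, which is 2 doublings, and DG at 5.00 min rose from 15% to 26%. The doubling step, my name for the points of DG gained per doubling of c(D) at 1.5 equiv (a slope of yield on log charge), was therefore 5.5 points.

The flask stands one doubling above the dawn run, so I reckoned 20.5%. Birch turns the flask into the noon recipe, so I read 27% for it, 6.5 points above my figure.

The forecast gave 17%, lower than my figure, with 27% after birch: “Interpolating dawn and dusk at 1.5 equiv gives about 18%.”

The flask gave 18.0% and birch 26.0%. Birch gained 8.1 points and maple 1.5 points, so the choice was birch.

    2 G → J (k = 0.0300 M⁻¹ s⁻¹)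
    G ⇌ E, rate k2*([G] - [E]/K2) per volume of the first phase (partition coefficient = 2.40, kL = 0.00460 s⁻¹)
    D + G → DG (k = 0.0240 M⁻¹ s⁻¹)
    DG ⇌ X (K = 0.970, k = 0.0140 s⁻¹)
    G + DG → GDG (k = 0.00440 M⁻¹ s⁻¹)

My reckoning for the flask stood 2.5 points above the result, and the flask also held 14.4% of X at 5.00 min, which the DG figure does not show. I then carried the doubling step from the flask's result to the neighbouring flask, with c(D) at 0.56 M and the same equivalents and time. That neighbour lies 2 doublings above the flask, so the step gave 29.0%. The neighbouring flask gave 29.3% DG, with 25.3% of X beside it.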